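All runs come from a simulation for an exercise; noise was put on by code.

The ratio s = L/(L+E), the share asked of each set-up, fell in Sunday's closed flask from 83.3 % at 2.00 min to 74.9 % at 25.0 min, and two chemists read that fall differently.

| setting | Sunday's | Friday's | Saturday's | Thursday's | alder | cedar | larch | birch |
|---|---|---|---|---|---|---|---|---|
| Q | 14 mM | 7 mM | 10 mM | 14 mM | 14 mM | 14 mM (fed, over 32.0 min) | 14 mM | 14 mM |
| Z | 13.3 mM | 13.3 mM | 13.3 mM | 6.7 mM | 13.3 mM | 13.3 mM | 13.3 mM (fed, over 32.0 min) | 13.3 mM |
| remark | run made earlier | run made earlier | run made earlier | run made earlier | a single well-mixed tank run continuously and read at steady state, 40 min in it on average | a stirred flask in which Q is dosed at a steady rate over 32.0 min without added volume, worked up at 40 min | all but Z at the start; Z goes in evenly over 32.0 min, the run ends at 40 min | everything together in a closed stirred flask, run for 40 min |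
| time |  |  |  |  |  | 40 min | 40 min | 40 min |

- Sunday's (time / min: L / %, E / %): 2.00: 32.4, 6.5; 3.00: 38.9, 10.3; 5.00: 48.2, 14.4; 8.00: 54.2, 17.1; 15.0: 61.2, 20.2; 25.0: 65.6, 22.0
- Friday's (time / min: L / %, E / %): 2.00: 37.0, 7.8; 3.00: 44.9, 11.4; 5.00: 56.0, 16.5; 8.00: 64.5, 19.9; 15.0: 71.7, 23.4; 25.0: 75.0, 24.6
- Saturday's (time / min: L / %, E / %): 2.00: 35.3, 7.0; 3.00: 43.0, 11.0; 5.00: 52.1, 15.3; 8.00: 59.8, 18.6; 15.0: 68.6, 22.7; 25.0: 72.9, 24.0
- Thursday's (time / min: L / %, E / %): 2.00: 18.2, 3.9; 4.00: 25.4, 7.2; 6.00: 28.8, 9.0; 12.0: 34.3, 11.0; 25.0: 36.2, 12.1

(standard deviation of a reading: 0.3 percentage points)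

- the stated concentrations are those of everything mixed, before any reaction; amounts are the same in each set-up
- the feed brings no volume worth counting
- the earlier runs were made in a closed, stirred flask

1. the set-up with the highest share of L in all that became L or E, at the outlet or at the end ("none" if the first two lie within 2 percentage points) (alder / cedar / larch / birch / none)
2. share of L in all that became L or E, at the outlet or at the end, alder
3. share of L in all that became L or E, at the outlet or at the end, cedar
4. share of L in all that became L or E, at the outlet or at the end, larch
5. share of L in all that became L or E, at the outlet or at the end, birch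

The first chemist reads kinetic control: L comes first and E later, so a tank or a slow feed, whose pool P = L+E stays young, should hold s above the closed flask by more than 2 percentage points.

The second reads thermodynamic control, since the last share is 75.3 % on Friday's run and 74.9 % on Thursday's, with very different charges. She calls that balance share s∞, and e its complement, the balance share of E. The rise of E between 2.00 min and 5.00 min on Friday's run, set against the mean distance of E from eP, then reads θ = 0.805 min. This lag, the time constant on which E closes its distance to the balance, has the inverse λ.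

A pool growing or renewed at a steady fractional rate g keeps an excess over the balance, δ = s − s∞ = e·g/(g+λ). In alder g is the reciprocal of the mean time τ = 40 min, and because θ is far shorter than τ, she reckons alder at 75.8 %. The first chemist keeps the young pool: on Sunday's run between 2.00 min and 3.00 min, g reads 0.235 min⁻¹ against λ of 1.24 min⁻¹, and s at 3.00 min reads 79.1 %, above s∞.

The forecast takes the second side, “every set-up should end near equilibrium”, with alder 75.6 %, cedar 75.2 %, larch 75.2 %, birch 75 % and best none; its alder lies 0.20 points below the reckoning above.

The simulation gives alder 75.7 %, cedar 75.4 %, larch 75.4 %, birch 75.2 %, so best is none, the top two lying 0.30 points apart.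

Q + Z → L (k = 0.420 M⁻¹ s⁻¹); L ⇌ E (K = 0.330, k = 0.00510 s⁻¹); Z → J (k = 1.90 × 10⁻⁶ s⁻¹) The turning of Z into J, with half-life 100 h, does not move alder's share. The lag puts alder's excess at 0.49 points. In birch read at 10 min, with Q, L and E at 24.6 %, 57.1 % and 18.3 % of the Q charged and Z at 20.6 % of its own charge, the rate constant 0.42 M⁻¹ s⁻¹ gives g = 0.0224 min⁻¹, so the lag gives s = 75.7 %, and that flask stands at 75.7 %.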